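**Strategy**

The route rests on cutting the C2–C3 bond of indole A, the indole joined through C3 to the methine carbon (C3 of the propanediol chain) and unsubstituted at C2. That pattern is what a tin-mediated radical cyclisation of an o-isocyanostyrene delivers: in one operation the pyrrole ring of indole A is closed, C2 is left as C–H, and the radical lands on the methine carbon, where hydrogen-atom transfer beside the glyceraldehyde-derived dioxolane creates the second stereocentre. The precursor is a trisubstituted styrene carrying 2-isocyanophenyl on one alkene carbon and, on the other, the (S)-dioxolane and the N-unprotected, O-silylated tryptophol indol-2-yl (indole B).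

Key step: step 9

Assumptions and design remarks:
- Aldehyde 1 is taken freshly distilled (it oligomerises on storage); the volatile alkyne 2 is carried forward as a concentrated solution.
- Stereochemical bookkeeping: the target is (2S,3R). Its carbinol centre C2 is the stereocentre of (R)-1, unchanged in space (only the descriptor changes with the substituents). The methine centre C3 is made in step 9.
- Indole B carries no N-protecting group. An N-arenesulfonyl group would sit next to the radical centre (risk of ipso attack, loss of coplanarity). The free N–H can instead hydrogen-bond to the dioxolane oxygen and order the radical, and the end game shrinks to one mild acid treatment.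
- The aryl–alkene is assembled by borylcupration and Suzuki coupling, which is one step longer than a direct hydroarylation with a 2-borylindole but is judged more dependable.

**Route**

Step 1
Reactants: 1 (R)-2,2-dimethyl-1,3-dioxolane-4-carbaldehyde
Product: 2 (S)-4-ethynyl-2,2-dimethyl-1,3-dioxolane
Conditions: dimethyl (1-diazo-2-oxopropyl)phosphonate, K2CO3, MeOH, 0 °C to rt
Reagents that add atoms: dimethyl (1-diazo-2-oxopropyl)phosphonate, CC(=O)C(=[N+]=[N-])P(=O)(OC)OC
Why: Seyferth–Gilbert homologation in its Ohira–Bestmann form turns the aldehyde into the terminal alkyne under carbonate base at low temperature, conditions mild enough that the α-alkoxy stereocentre should be carried over unchanged (the descriptor changes from R to S only because the substituent ranking changes).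

Step 2
Reactants: 3 2-iodoaniline
Product: 4 N-(2-iodophenyl)formamide
Conditions: HCO2H/Ac2O (premixed), THF, 0 °C to rt
Reagents that add atoms: formic acid, O=CO, transferred as acetic formic anhydride, CC(=O)OC=O
Why: N-Formylation of the aniline by the mixed anhydride (acyl transfer) installs the latent isocyanide carbon at the outset, and the ortho iodide is untouched.

Step 3
Reactants: 4 N-(2-iodophenyl)formamide; 2 (S)-4-ethynyl-2,2-dimethyl-1,3-dioxolane
Product: 5 N-(2-{[(4S)-2,2-dimethyl-1,3-dioxolan-4-yl]ethynyl}phenyl)formamide
Conditions: Pd(PPh3)2Cl2 (cat.), CuI (cat.), Et3N, THF, rt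
Reagents that add atoms: none
Why: Sonogashira coupling of an aryl iodide with a terminal alkyne runs at room temperature, where the formanilide does not cyclise onto the alkyne and the acetonide and its stereocentre are inert.

Step 4
Reactants: 5 N-(2-{[(4S)-2,2-dimethyl-1,3-dioxolan-4-yl]ethynyl}phenyl)formamide
Product: 6 N-(2-{(Z)-2-[(4S)-2,2-dimethyl-1,3-dioxolan-4-yl]-2-(4,4,5,5-tetramethyl-1,3,2-dioxaborolan-2-yl)ethenyl}phenyl)formamide
Conditions: B2pin2, CuCl (cat.), P(p-tol)3 (cat.), NaOtBu (cat.), MeOH (2 equiv), THF, rt
Reagents that add atoms: bis(pinacolato)diboron, CC1(C)OB(OC1(C)C)B1OC(C)(C)C(C)(C)O1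
Why: Copper-catalysed borylcupration followed by protonation (formal syn-hydroboration of an internal alkyne) should place boron on the alkyne carbon remote from the arene, because copper prefers the benzylic carbon, and it adds H and B to the same side, which fixes the connectivity needed for the trisubstituted alkene.

Step 5
Reactants: 7 tryptophol, 2-(1H-indol-3-yl)ethanol
Product: 8 3-[2-(tert-butyldimethylsilyloxy)ethyl]-1H-indole
Conditions: TBSCl, imidazole, DMF, 0 °C to rt
Reagents that add atoms: tert-butyldimethylsilyl chloride, CC(C)(C)[Si](C)(C)Cl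
Why: Imidazole-promoted silylation (silyl ether formation) protects the primary alcohol against NBS and POCl3 while leaving the indole N–H free.

Step 6
Reactants: 8 3-[2-(tert-butyldimethylsilyloxy)ethyl]-1H-indole
Product: 9 2-bromo-3-[2-(tert-butyldimethylsilyloxy)ethyl]-1H-indole
Conditions: NBS (1.0 equiv), silica gel, CH2Cl2, 0 °C to rt, dark
Reagents that add atoms: N-bromosuccinimide, O=C1CCC(=O)N1Br
Why: Electrophilic aromatic substitution of a 3-alkylindole with NBS should deliver bromine to the only free position of the pyrrole ring, C2, without touching the silyl ether.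

Step 7
Reactants: 6 N-(2-{(Z)-2-[(4S)-2,2-dimethyl-1,3-dioxolan-4-yl]-2-(4,4,5,5-tetramethyl-1,3,2-dioxaborolan-2-yl)ethenyl}phenyl)formamide; 9 2-bromo-3-[2-(tert-butyldimethylsilyloxy)ethyl]-1H-indole
Product: 10 N-(2-{(Z)-2-{3-[2-(tert-butyldimethylsilyloxy)ethyl]-1H-indol-2-yl}-2-[(4S)-2,2-dimethyl-1,3-dioxolan-4-yl]ethenyl}phenyl)formamide
Conditions: Pd(OAc)2 (cat.), SPhos (cat.), K3PO4, 1,4-dioxane/H2O, 60 °C
Reagents that add atoms: none
Why: Suzuki–Miyaura coupling of the alkenylboronate with the 2-bromoindole proceeds with retention at the alkene, and a dialkylbiarylphosphine ligand with phosphate base is the combination established for hindered partners and for halides bearing a free N–H.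

Step 8
Reactants: 10 N-(2-{(Z)-2-{3-[2-(tert-butyldimethylsilyloxy)ethyl]-1H-indol-2-yl}-2-[(4S)-2,2-dimethyl-1,3-dioxolan-4-yl]ethenyl}phenyl)formamide
Product: 11 3-[2-(tert-butyldimethylsilyloxy)ethyl]-2-[(Z)-1-[(4S)-2,2-dimethyl-1,3-dioxolan-4-yl]-2-(2-isocyanophenyl)ethenyl]-1H-indole
Conditions: POCl3, Et3N, CH2Cl2, −30 to 0 °C
Reagents that add atoms: none
Why: Dehydration of an N-arylformamide with POCl3 and excess tertiary amine (formamide-to-isocyanide dehydration) is fast below 0 °C, and the amine buffer should keep the acetonide, the silyl ether and the 2-vinylindole intact.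

Step 9
Reactants: 11 3-[2-(tert-butyldimethylsilyloxy)ethyl]-2-[(Z)-1-[(4S)-2,2-dimethyl-1,3-dioxolan-4-yl]-2-(2-isocyanophenyl)ethenyl]-1H-indole
Product: 13 3-[2-(tert-butyldimethylsilyloxy)ethyl]-2-{(R)-[(4S)-2,2-dimethyl-1,3-dioxolan-4-yl](1H-indol-3-yl)methyl}-1H-indole, via 2-tributylstannylindole 12 (not isolated)
Conditions: Bu3SnH (1.3 equiv), AIBN (0.1 equiv), degassed toluene (0.02 M), 80 °C; then 1 M aq. HCl, Et2O, 0 °C, 10 min
Reagents that add atoms: none
Why: Bu3Sn• adds to the isocyanide carbon to give a stannylimidoyl radical, which closes the pyrrole ring of indole A by 5-exo-trig attack on the unsubstituted styrene carbon (the future C3), forming the C2–C3 bond and placing the radical on the fully substituted carbon, where the indol-2-yl group of indole B stabilises it; hydrogen transfer from Bu3SnH and aromatisation give the 2-stannylindole 12, which is protodestannylated on acidic work-up to 13. The closest known reaction type is the Fukuyama indole synthesis from o-alkenylphenyl isocyanides, combined with 1,2-induction in hydrogen-atom transfer to an acyclic radical next to a ring stereocentre. Both alkene isomers feed the same radical and the dioxolane centre is a spectator, so the one selectivity required is the face of hydrogen delivery. The new methine stereocentre is controlled by the (S)-dioxolane: in toluene the N–H of indole B should hydrogen-bond to the ring oxygen O3 and hold it in the plane of the delocalised radical, so that the ring CH2 (C5) covers one face and the stannane delivers hydrogen to the other, which corresponds to the (R)-methine of the target. The sp3 C3 created in the ring closure also flanks the radical, but it becomes planar again when the ring aromatises, so the methine epimer is the only stereochemical by-product and would be removed by chromatography of 13. The free N–H of indole B is deliberate: it offers the hydrogen bond, keeps the indol-2-yl coplanar with the radical, and leaves no arenesulfonyl group that could intercept the radical by ipso attack.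

Step 10
Reactants: 13 3-[2-(tert-butyldimethylsilyloxy)ethyl]-2-{(R)-[(4S)-2,2-dimethyl-1,3-dioxolan-4-yl](1H-indol-3-yl)methyl}-1H-indole
Product: 14 colletotryptin A, (2S,3R)-3-[3-(2-hydroxyethyl)-1H-indol-2-yl]-3-(1H-indol-3-yl)propane-1,2-diol
Conditions: AcOH/THF/H2O (3:1:1), 40 °C
Reagents that add atoms: none
Why: Acid-catalysed hydrolysis of the acetonide and of the primary silyl ether (acetal hydrolysis and desilylation) should occur together in aqueous acetic acid, which is mild enough not to ionise the bis(indolyl)methine or to touch either stereocentre.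

**Compound list**

1 | (R)-2,2-dimethyl-1,3-dioxolane-4-carbaldehyde | O=C[C@H]1COC(C)(C)O1 | starting material
2 | (S)-4-ethynyl-2,2-dimethyl-1,3-dioxolane | C#C[C@H]1COC(C)(C)O1 | intermediate
3 | 2-iodoaniline | Nc1ccccc1I | starting material
4 | N-(2-iodophenyl)formamide | O=CNc1ccccc1I | intermediate
5 | N-(2-{[(4S)-2,2-dimethyl-1,3-dioxolan-4-yl]ethynyl}phenyl)formamide | O=CNc1ccccc1C#C[C@H]1COC(C)(C)O1 | intermediate
6 | N-(2-{(Z)-2-[(4S)-2,2-dimethyl-1,3-dioxolan-4-yl]-2-(4,4,5,5-tetramethyl-1,3,2-dioxaborolan-2-yl)ethenyl}phenyl)formamide | O=CNc1ccccc1/C=C(/B1OC(C)(C)C(C)(C)O1)[C@H]1COC(C)(C)O1 | intermediate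
7 | tryptophol, 2-(1H-indol-3-yl)ethanol | OCCc1c[nH]c2ccccc12 | starting material
8 | 3-[2-(tert-butyldimethylsilyloxy)ethyl]-1H-indole | CC(C)(C)[Si](C)(C)OCCc1c[nH]c2ccccc12 | intermediate
9 | 2-bromo-3-[2-(tert-butyldimethylsilyloxy)ethyl]-1H-indole | CC(C)(C)[Si](C)(C)OCCc1c(Br)[nH]c2ccccc12 | intermediate
10 | N-(2-{(Z)-2-{3-[2-(tert-butyldimethylsilyloxy)ethyl]-1H-indol-2-yl}-2-[(4S)-2,2-dimethyl-1,3-dioxolan-4-yl]ethenyl}phenyl)formamide | O=CNc1ccccc1/C=C(/c1[nH]c2ccccc2c1CCO[Si](C)(C)C(C)(C)C)[C@H]1COC(C)(C)O1 | intermediate
11 | 3-[2-(tert-butyldimethylsilyloxy)ethyl]-2-[(Z)-1-[(4S)-2,2-dimethyl-1,3-dioxolan-4-yl]-2-(2-isocyanophenyl)ethenyl]-1H-indole | [C-]#[N+]c1ccccc1/C=C(/c1[nH]c2ccccc2c1CCO[Si](C)(C)C(C)(C)C)[C@H]1COC(C)(C)O1 | intermediate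
12 | 3-[2-(tert-butyldimethylsilyloxy)ethyl]-2-{(R)-[(4S)-2,2-dimethyl-1,3-dioxolan-4-yl][2-(tributylstannyl)-1H-indol-3-yl]methyl}-1H-indole | CC(C)(C)[Si](C)(C)OCCc1c([C@@H](c2c([Sn](CCCC)(CCCC)CCCC)[nH]c3ccccc23)[C@H]2COC(C)(C)O2)[nH]c2ccccc12 | intermediate
13 | 3-[2-(tert-butyldimethylsilyloxy)ethyl]-2-{(R)-[(4S)-2,2-dimethyl-1,3-dioxolan-4-yl](1H-indol-3-yl)methyl}-1H-indole | CC(C)(C)[Si](C)(C)OCCc1c([C@@H](c2c[nH]c3ccccc23)[C@H]2COC(C)(C)O2)[nH]c2ccccc12 | intermediate
14 | colletotryptin A, (2S,3R)-3-[3-(2-hydroxyethyl)-1H-indol-2-yl]-3-(1H-indol-3-yl)propane-1,2-diol | OCCc1c([C@@H](c2c[nH]c3ccccc23)[C@H](O)CO)[nH]c2ccccc12 | target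

**Step count and risks**

Total step count: 10.
Longest linear sequence: 7 steps (steps 1, 3, 4, 7, 8, 9 and 10, from aldehyde 1).

Steps most likely to fail:

(1) Step 9. What may go wrong: hydrogen transfer to the planar methine radical is not face-selective, or prefers the face that leads to the methine epimer. The hydrogen bond may not hold at 80 °C, or the neighbouring sp3 carbon of the half-formed indole may impose its own bias. Lower temperature (Et3B/air initiation) and a bulkier donor such as (Me3Si)3SiH would be tried first. The fallback forms the methine–C3 bond of indole A by an ionic instead of a radical reaction; it sets out from 8 and 1 and comes back at 13. Indole 8 is deprotonated with BuLi in THF at −78 °C and treated with CO2 to give lithium 3-[2-(tert-butyldimethylsilyloxy)ethyl]indole-1-carboxylate F1. F1 is lithiated at C2 with t-BuLi in the same flask and added to aldehyde 1. Aqueous work-up, with loss of CO2, gives {3-[2-(tert-butyldimethylsilyloxy)ethyl]-1H-indol-2-yl}[(4R)-2,2-dimethyl-1,3-dioxolan-4-yl]methanol F2 as a mixture of carbinol epimers, which is of no consequence. A catalytic Brønsted acid such as diphenyl phosphate in CH2Cl2 at low temperature should ionise F2 to the 2-alkylidene-2H-indolium ion, which alkylates commercial indole at C3 in a Friedel–Crafts reaction to give 13. The dioxolane again chooses the face of the planar intermediate, but the entering group is now the indole and not hydrogen, so attack on the same face gives the opposite methine configuration. The ionic route should therefore complement the radical one.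

(2) Step 4. What may go wrong: the boryl group is delivered to the alkyne carbon next to the arene, because the propargylic oxygen draws copper to its own side. The misplaced alkenylcopper then expels the dioxolane oxygen to give an allene. The fallback replaces borylcupration and cross-coupling by a carborhodation; it sets out from 8 and 5 and comes back at 10. Iridium-catalysed C–H borylation of 8 ([Ir(OMe)(cod)]2, 4,4′-di-tert-butyl-2,2′-bipyridine, B2pin2, THF), which is C2-selective for N–H indoles, gives 3-[2-(tert-butyldimethylsilyloxy)ethyl]-2-(4,4,5,5-tetramethyl-1,3,2-dioxaborolan-2-yl)-1H-indole F3. Rhodium-catalysed syn-hydroarylation of alkyne 5 with F3 ([Rh(OH)(cod)]2, 1,4-dioxane/H2O, 60 °C) then puts the indol-2-yl group directly on the alkyne carbon remote from the arene. Rhodium sits on the benzylic carbon, where the ortho formamide can chelate it, and protonolysis gives 10. Steps 4, 6 and 7 are then not needed.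

(3) Step 7. What may go wrong: transmetalation of the hindered, α-branched alkenylboronate is slow, so that protodeboronation of 6 and decomposition of the light- and acid-sensitive bromide 9 win. The fallback reverses the polarity of the coupling partners; it sets out from 6 and 8 and comes back at 10. Iododeboronation of 6 (I2, aq. NaOH, THF, 0 °C) gives N-(2-{(E)-2-[(4R)-2,2-dimethyl-1,3-dioxolan-4-yl]-2-iodoethenyl}phenyl)formamide F4; the alkene geometry is of no consequence for step 9. Suzuki–Miyaura coupling of F4 with the stable 3-[2-(tert-butyldimethylsilyloxy)ethyl]-2-(4,4,5,5-tetramethyl-1,3,2-dioxaborolan-2-yl)-1H-indole F3, made from 8 as under (2), gives 10. Steps 6 and 7 are replaced.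

Further compounds
F1 | step 9 | lithium 3-[2-(tert-butyldimethylsilyloxy)ethyl]indole-1-carboxylate | CC(C)(C)[Si](C)(C)OCCc1cn(C(=O)[O-])c2ccccc12.[Li+]
F2 | step 9 | {3-[2-(tert-butyldimethylsilyloxy)ethyl]-1H-indol-2-yl}[(4R)-2,2-dimethyl-1,3-dioxolan-4-yl]methanol | CC(C)(C)[Si](C)(C)OCCc1c(C(O)[C@H]2COC(C)(C)O2)[nH]c2ccccc12
F3 | step 4 | 3-[2-(tert-butyldimethylsilyloxy)ethyl]-2-(4,4,5,5-tetramethyl-1,3,2-dioxaborolan-2-yl)-1H-indole | CC(C)(C)[Si](C)(C)OCCc1c(B2OC(C)(C)C(C)(C)O2)[nH]c2ccccc12
F4 | step 7 | N-(2-{(E)-2-[(4R)-2,2-dimethyl-1,3-dioxolan-4-yl]-2-iodoethenyl}phenyl)formamide | O=CNc1ccccc1/C=C(/I)[C@H]1COC(C)(C)O1
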